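Ring A, the butyrylfilicinic acid ring (C1 ketone, C2 bridge carbon, C3 enol carbon, C4 CMe2, C5 enol carbon, C6 butyryl-bearing carbon), alternates acceptor and donor carbons, and quaternary C4 cannot enolise. It is cut at C1–C2 and C3–C4 into a four-carbon donor–acceptor unit and an acetyl acceptor–donor unit. The precursor is an isoxazole ester that masks the C5/butyryl diketone: lithiation of its isopropyl methine, acetylation (C3–C4) and Dieckmann closure of the only possible ketone enolate onto the ester (C1–C2) build ring A in one flask. After unmasking, Mannich bases deliver quinone methides that join rings A–D through the three CH2 bridges in a fixed order.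

Key step: step 2

Remark: the target has no stereocentre and is drawn as one enol tautomer, so all keto–enol tautomers count as one compound; oxime 1 is used as its commercial E/Z mixture and phlorobutyrophenone 16 is taken as a catalogue chemical.

Step 1
Reactants: 1 butanal oxime; 2 methyl 4-methyl-3-oxopentanoate
Product: 5 methyl 5-isopropyl-3-propylisoxazole-4-carboxylate, via N-hydroxybutanimidoyl chloride 3 (not isolated), via butanenitrile oxide 4 (not isolated)
Conditions: 1, NCS, DMF, 23→40 °C; solution added slowly to 2, NaOMe, MeOH, 0→23 °C
Reagents that add atoms: N-chlorosuccinimide, O=C1CCC(=O)N1Cl (its chlorine appears only in 3)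
Why: Chlorination of the aldoxime and dehydrochlorination give the nitrile oxide, whose carbon is attacked by the enolate carbon of 2 while the oxime oxygen condenses with the isobutyryl ketone and water is lost (nitrile oxide–β-keto ester isoxazole synthesis), so that isopropyl ends at C5, the ester at C4 and propyl at C3 of the isoxazole.

Step 2
Reactants: 5 methyl 5-isopropyl-3-propylisoxazole-4-carboxylate; 6 acetyl chloride
Product: 9 6-hydroxy-7,7-dimethyl-3-propyl-1,2-benzisoxazol-4(7H)-one, via lateral lithio species 7 (not isolated), via methyl ketone 8 (not isolated)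
Conditions: LiN(iPr)2 (1.1 equiv), THF, −78 °C; 6 (1.1 equiv), −78 °C; LiN(SiMe3)2 (2.5 equiv), −78→23 °C; aq. HCl
Reagents that add atoms: lithium diisopropylamide, [Li+].CC(C)[N-]C(C)C (its lithium appears only in 7)
Why: LiN(iPr)2 removes the methine proton of the 5-isopropyl group, the only C–H that is vinylogous to the ester through the ring C=C bond (the α-CH2 of the 3-propyl group is only aza-allylic and far less acidic), and the tertiary carbanion 7 is C-acetylated by 6 with recovery of the heteroaromatic ring, which forms C3–C4 and the quaternary carbon. In ketone 8 the CMe2 carbon bears no hydrogen, so LiN(SiMe3)2 can form only the methyl enolate, which attacks the neighbouring methyl ester in a Dieckmann condensation, forms C1–C2 and expels methoxide, and deprotonation of the vinylogous acid 9 makes the sequence irreversible. The closest known reaction types are the lateral lithiation–acylation of 5-alkylisoxazoles and ortho-toluates and the Claisen-type closures onto isoxazole-4-carboxylates, run here in tandem as a formal (4+2) annulation. The one ring that closes is the six-membered carbocycle, by a 6-(enolendo)-exo-trig closure helped by the gem-dimethyl (Thorpe–Ingold) effect. No stereocentre is formed. The step needs C- over O-cyclisation: the enol lactone from O-attack would carry an exocyclic methylene group, cannot become an aromatic pyranone because of the CMe2 carbon, and is reopened by methoxide, so the material should drain to the stabilised dione anion.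

Step 3
Reactants: 9 6-hydroxy-7,7-dimethyl-3-propyl-1,2-benzisoxazol-4(7H)-one
Product: 11 butyrylfilicinic acid (2-butanoyl-3,5-dihydroxy-4,4-dimethylcyclohexa-2,5-dien-1-one), via enaminone 10 (not isolated)
Conditions: H2 (1 atm), Pd/C, EtOH, 23 °C; filter; 1 M aq. NaOH, 60 °C; aq. HCl
Reagents that add atoms: water, O
Why: Hydrogenolysis of the weak N–O bond of a 4-acylisoxazole gives the vinylogous amide 10, and addition–elimination of hydroxide at its amino-bearing carbon releases ammonia and the β-triketone (standard unmasking of an isoxazole as a 1,3-dicarbonyl group), while the enolised dione resists mild hydrogenation.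

Step 4
Reactants: 11 butyrylfilicinic acid
Product: 12 2-butanoyl-6-[(dimethylamino)methyl]-3,5-dihydroxy-4,4-dimethylcyclohexa-2,5-dien-1-one
Conditions: CH2(NMe2)2 (1.1 equiv), CH2Cl2, 0→23 °C
Reagents that add atoms: N,N,N',N'-tetramethylmethanediamine, CN(C)CN(C)C
Why: Mannich reaction in which the acidic triketone protonates the aminal and the iminium ion is captured at C2, the only unsubstituted donor carbon of ring A, to give a stable zwitterionic Mannich base.

Step 5
Reactants: 13 2-methylbenzene-1,3,5-triol
Product: 14 1-(2,4,6-trihydroxy-3-methylphenyl)butan-1-one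
Conditions: PrCOCl, AlCl3, CH2Cl2–PhNO2, 0→40 °C; aq. HCl
Reagents that add atoms: butanoyl chloride, CCCC(=O)Cl
Why: Friedel–Crafts acylation at one of the two equivalent free positions of the electron-rich ring, after which the chelated ketone deactivates the ring against a second acylation.

Step 6
Reactants: 14 1-(2,4,6-trihydroxy-3-methylphenyl)butan-1-one
Product: 15 1-{3-[(dimethylamino)methyl]-2,4,6-trihydroxy-5-methylphenyl}butan-1-one
Conditions: CH2(NMe2)2 (1.5 equiv), EtOH, 0→23 °C
Reagents that add atoms: N,N,N',N'-tetramethylmethanediamine, CN(C)CN(C)C
Why: Mannich reaction at the single free ring position of 14, run cold and with excess aminal so that the Mannich base does not go on to a methylene-bridged dimer.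

Step 7
Reactants: 16 1-(2,4,6-trihydroxyphenyl)butan-1-one (two molecules)
Product: 17 1,1'-[methylenebis(2,4,6-trihydroxybenzene-3,1-diyl)]dibutan-1-one
Conditions: 37% aq. CH2O (0.35 equiv), cat. HCl, MeOH–H2O, 23 °C
Reagents that add atoms: formaldehyde, C=O
Why: Hydroxymethylation followed by Friedel–Crafts-type alkylation of a second molecule of 16 (phenol–formaldehyde condensation), with formaldehyde as limiting reagent so that growth beyond the dimer is held back.

Step 8
Reactants: 15 ring D Mannich base; 17 methylene-bridged dimer (rings B and C)
Product: 19 trimer of rings B, C and D with one free position on ring B, via ortho-quinone methide 18 (not isolated)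
Conditions: 17 (3 equiv), 1,4-dioxane–AcOH, 80 °C
Reagents that add atoms: none
Why: Loss of dimethylamine from the phenolic Mannich base gives ortho-quinone methide 18, which is trapped by conjugate addition of a free ring carbon of 17 (quinone methide arylation), 15 having no free ring position of its own and the excess of 17 favouring single alkylation.

Step 9
Reactants: 12 ring A Mannich base; 19 trimer of rings B, C and D
Product: 21 target CNP0246352.0, via methylidene triketone 20 (not isolated)
Conditions: 1,4-dioxane–AcOH, 45 °C
Reagents that add atoms: none
Why: Retro-Michael loss of dimethylamine from 12 gives the strongly electrophilic methylidene triketone 20, and conjugate addition of the only free aromatic carbon of 19 (ring B) followed by re-enolisation closes the last CH2 bridge, the acetic acid binding the amine so that base-induced exchange of the bridges is suppressed.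

Compound list
1 | butanal oxime | CCCC=NO | starting material
2 | methyl 4-methyl-3-oxopentanoate | COC(=O)CC(=O)C(C)C | starting material
3 | N-hydroxybutanimidoyl chloride | CCCC(Cl)=NO | intermediate
4 | butanenitrile oxide | CCCC#[N+][O-] | intermediate
5 | methyl 5-isopropyl-3-propylisoxazole-4-carboxylate | CCCc1noc(C(C)C)c1C(=O)OC | intermediate
6 | acetyl chloride | CC(=O)Cl | starting material
7 | lateral lithio species of 5 (carbanion at the isopropyl carbon) | [Li+].CCCc1noc([C-](C)C)c1C(=O)OC | intermediate
8 | methyl 5-(2-methyl-3-oxobutan-2-yl)-3-propylisoxazole-4-carboxylate | CCCc1noc(C(C)(C)C(C)=O)c1C(=O)OC | intermediate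
9 | 6-hydroxy-7,7-dimethyl-3-propyl-1,2-benzisoxazol-4(7H)-one | CCCc1noc2c1C(=O)C=C(O)C2(C)C | intermediate
10 | 2-(1-aminobutylidene)-5-hydroxy-4,4-dimethylcyclohex-5-ene-1,3-dione | CCCC(N)=C1C(=O)C=C(O)C(C)(C)C1=O | intermediate
11 | butyrylfilicinic acid | CCCC(=O)C1=C(O)C(C)(C)C(O)=CC1=O | intermediate
12 | 2-butanoyl-6-[(dimethylamino)methyl]-3,5-dihydroxy-4,4-dimethylcyclohexa-2,5-dien-1-one | CCCC(=O)C1=C(O)C(C)(C)C(O)=C(CN(C)C)C1=O | intermediate
13 | 2-methylbenzene-1,3,5-triol | Cc1c(O)cc(O)cc1O | starting material
14 | 1-(2,4,6-trihydroxy-3-methylphenyl)butan-1-one | CCCC(=O)c1c(O)cc(O)c(C)c1O | intermediate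
15 | 1-{3-[(dimethylamino)methyl]-2,4,6-trihydroxy-5-methylphenyl}butan-1-one | CCCC(=O)c1c(O)c(C)c(O)c(CN(C)C)c1O | intermediate
16 | 1-(2,4,6-trihydroxyphenyl)butan-1-one (phlorobutyrophenone) | CCCC(=O)c1c(O)cc(O)cc1O | starting material
17 | 1,1'-[methylenebis(2,4,6-trihydroxybenzene-3,1-diyl)]dibutan-1-one | CCCC(=O)c1c(O)cc(O)c(Cc2c(O)cc(O)c(C(=O)CCC)c2O)c1O | intermediate
18 | ortho-quinone methide of ring D | C=C1C(=O)C(C(=O)CCC)=C(O)C(C)=C1O | intermediate
19 | trimer of rings B, C and D | CCCC(=O)c1c(O)cc(O)c(Cc2c(O)c(Cc3c(O)c(C)c(O)c(C(=O)CCC)c3O)c(O)c(C(=O)CCC)c2O)c1O | intermediate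
20 | 2-butanoyl-3-hydroxy-4,4-dimethyl-6-methylidenecyclohex-2-ene-1,5-dione | C=C1C(=O)C(C(=O)CCC)=C(O)C(C)(C)C1=O | intermediate
21 | CNP0246352.0 (tetramer of rings A, B, C and D) | CCCC(=O)C1=C(O)C(C)(C)C(O)=C(Cc2c(O)c(Cc3c(O)c(Cc4c(O)c(C)c(O)c(C(=O)CCC)c4O)c(O)c(C(=O)CCC)c3O)c(O)c(C(=O)CCC)c2O)C1=O | target

Total step count: 9. Longest linear sequence: 5 steps (1, 2, 3, 4, 9).

Steps most likely to fail

Step 2. The hindered tertiary carbanion may act as a base toward acetyl chloride or toward ketone 8 instead of being acylated. Metalation may also stray to the propyl chain, or the anion may condense with the ester of a second molecule. The fallback does not build ring A but carves it out of an aromatic ring. Dearomatising double C-methylation of phlorobutyrophenone (MeI, NaOMe, MeOH, 0→23 °C) sets out from 16 and comes back to the route at 11, so that steps 1–3 are dropped. It makes no compound outside the list (F0).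

Step 8. A second alkylation of the bifunctional dimer may occur, and heat may fragment and recombine its CH2 bridge, which would scramble the ring order. The fallback is a dimer-plus-dimer assembly that never uses a bifunctional dimer.
- It sets out from 15, 12 and 16.
- 15 is heated with an excess of monomer 16 in 1,4-dioxane–AcOH to give the ring C–D dimer F1.
- Aminomethylation of its one free position with CH2(NMe2)2 gives the Mannich base of the ring C–D dimer F2.
- Separately, 12 and an excess of 16 give the ring A–B dimer F3.
- Union of F2 with F3 under the conditions of step 9 comes back to the route at 21, bypassing 17 and 19.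

Step 9. Retro-Mannich reversal may free the ring A nucleophile, which would then capture the methide (homocoupling). Amine-induced bridge exchange in the product may also compete with the cross-coupling. The fallback replaces methide chemistry by a reductive alkylation and sets out from 19 and 11. Vilsmeier–Haack formylation (POCl3, DMF, EtOAc) of the only free position of 19 gives the trimer aldehyde F4. Knoevenagel condensation of F4 with 11 in the presence of proline and a Hantzsch ester then reduces the alkylidene as it forms (organocatalytic reductive alkylation of a cyclic 1,3-dione). This comes back to the route at 21 without any free amine base or accumulating methide.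

Further compounds
F0 | step 2 | none | none
F1 | step 8 | ring C–D dimer | CCCC(=O)c1c(O)cc(O)c(Cc2c(O)c(C)c(O)c(C(=O)CCC)c2O)c1O
F2 | step 8 | Mannich base of the ring C–D dimer | CCCC(=O)c1c(O)c(CN(C)C)c(O)c(Cc2c(O)c(C)c(O)c(C(=O)CCC)c2O)c1O
F3 | step 8 | ring A–B dimer | CCCC(=O)C1=C(O)C(C)(C)C(O)=C(Cc2c(O)cc(O)c(C(=O)CCC)c2O)C1=O
F4 | step 9 | trimer aldehyde | CCCC(=O)c1c(O)c(C=O)c(O)c(Cc2c(O)c(Cc3c(O)c(C)c(O)c(C(=O)CCC)c3O)c(O)c(C(=O)CCC)c2O)c1O
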